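**Plan**

- Retrosynthetic cuts: first the imide C16–N bond and C12–C13 (acyl transfer to a nitrile-derived amide; syn-aldol). Then C9–C10 together with C4–C5, which opens ring B and ring A to the acyclic triene 13. Then C8–C17, C7–C8, C5–C6 and the two C–C bonds flanking C2.
- Enabling feature: C4 (gem-dimethyl), C10 (quaternary, methyl-bearing) and C8 (bearing the C17 methylidene) are three successive tertiary stations of a head-to-tail chain C18=C4 / C5=C10 / C9=C8. The exocyclic C8=C17 bond is the scar of an allylsilane whose Me3Si helper is expelled in the ring-forming step itself.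
- Forward order: linear chain assembly, then ring A (C4–C5) and ring B (C9–C10) in one cobalt-hydride-initiated operation, then the side-chain aldol, and last the succinimide ring.
- Stereochemistry: C2 from (R)-epichlorohydrin with one Appel inversion; C7 from ligand-controlled alkynylation; C5, C9 and C10 from the chair–chair bicyclisation (E-alkene, Z-allylsilane, equatorial Cl and OAc); C12 and C13 from the (R)-benzyloxazolidinone.

Key step: step 9

Remark: positions follow labdane numbering (ring A = C1–C5 and C10; ring B = C5–C10; C17 = methylidene carbon; C18 = the chain-terminal CH2 that becomes one C4 methyl). The target is (2S,5S,7S,9R,10S,12S,13R); compounds 1, 9, 17 and 18 are taken as commercial.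

**Route**

Step 1
Reactants: 1 (R)-epichlorohydrin
Product: 2 (2R)-1-chloro-4-methylpent-4-en-2-ol
Conditions: isopropenylmagnesium bromide, CuI (10 mol %), THF, −40 to −20 °C; aq NH4Cl
Reagents that add atoms: isopropenylmagnesium bromide, C=C(C)[Mg]Br
Why: copper-catalysed Grignard opening of the epoxide at its unsubstituted carbon should leave the chloride and the chiral-pool carbinol centre untouched.

Step 2
Reactants: 2 (2R)-1-chloro-4-methylpent-4-en-2-ol
Product: 4 (4R)-6-methylhept-6-en-1-yn-4-ol, via epoxide 3 (not isolated)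
Conditions: lithium acetylide–ethylenediamine complex (2.5 equiv), DMSO, 0 °C to rt
Reagents that add atoms: lithium acetylide–ethylenediamine complex, [Li]C#C.NCCN
Why: the alkoxide should close to the terminal epoxide (intramolecular Williamson displacement) and the acetylide should open it at the CH2 terminus (SN2 epoxide alkynylation), so the C–O stereocentre is never a reaction site.

Step 3
Reactants: 4 (4R)-6-methylhept-6-en-1-yn-4-ol
Product: 5 (4S)-4-chloro-6-methylhept-6-en-1-yne
Conditions: PPh3, CCl4, CH2Cl2, 40 °C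
Reagents that add atoms: carbon tetrachloride, ClC(Cl)(Cl)Cl
Why: Appel chlorination should displace the alkoxyphosphonium group by chloride in an SN2 step with inversion, which sets the (S)-chloride that becomes C2.

Step 4
Reactants: 5 (4S)-4-chloro-6-methylhept-6-en-1-yne
Product: 7 (3E,6S)-6-chloro-4,8-dimethylnona-3,8-dien-1-ol, via alkenylalane 6 (not isolated)
Conditions: Me3Al, Cp2ZrCl2 (20 mol %), CH2Cl2, 0 °C to rt; volatiles removed; n-BuLi, THF/hexane, −78 °C; ethylene oxide, −78 to 0 °C
Reagents that add atoms: trimethylaluminium, C[Al](C)C; ethylene oxide, C1CO1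
Why: Negishi zirconium-catalysed carboalumination should add methyl and aluminium syn across the terminal alkyne (methyl to the internal carbon), and the derived alkenylalanate should open ethylene oxide with retention, fixing the E-C5=C10 alkene while the 1,1-disubstituted alkene and the secondary chloride stay inert.

Step 5
Reactants: 7 (3E,6S)-6-chloro-4,8-dimethylnona-3,8-dien-1-ol
Product: 8 (3E,6S)-6-chloro-4,8-dimethylnona-3,8-dienal
Conditions: Dess–Martin periodinane, NaHCO3, CH2Cl2, 0 °C; used at once
Reagents that add atoms: none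
Why: buffered Dess–Martin oxidation should give the β,γ-unsaturated aldehyde without acid or base that could move the alkene into conjugation.

Step 6
Reactants: 8 (3E,6S)-6-chloro-4,8-dimethylnona-3,8-dienal; 9 tert-butyl(but-3-yn-1-yloxy)dimethylsilane
Product: 11 (5S,7E,10S)-1-[(tert-butyldimethylsilyl)oxy]-10-chloro-8,12-dimethyltrideca-7,12-dien-3-yn-5-ol, via alkynylzinc 10 (not isolated)
Conditions: 9 (2 equiv), Et2Zn (2 equiv), toluene, reflux; then (R)-BINOL (40 mol %), Ti(OiPr)4 (0.5 equiv), Et2O, rt; then 8, rt
Reagents that add atoms: none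
Why: BINOL–titanium-catalysed asymmetric alkynylzinc addition to an aldehyde, in which the (R)-ligand is expected to direct alkynyl transfer to the Re face and so set the (S)-carbinol that becomes C7, in an amine-free medium that should spare the skipped enal.

Step 7
Reactants: 11 (5S,7E,10S)-1-[(tert-butyldimethylsilyl)oxy]-10-chloro-8,12-dimethyltrideca-7,12-dien-3-yn-5-ol
Product: 12 (3Z,5S,7E,10S)-1-[(tert-butyldimethylsilyl)oxy]-10-chloro-8,12-dimethyl-4-[(trimethylsilyl)methyl]trideca-3,7,12-trien-5-ol
Conditions: Me3SiCH2MgCl (4 equiv), CuI (20 mol %), THF, 0 to 50 °C; aq NH4Cl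
Reagents that add atoms: (trimethylsilyl)methylmagnesium chloride, C[Si](C)(C)C[Mg]Cl
Why: copper-catalysed anti-carbomagnesiation of a propargylic alcohol should deliver the silylmethyl group to the proximal alkyne carbon (C8) while magnesium sits on C9 in a five-membered alkoxide chelate, so protonation leaves H9 cis to C7 and the C11 chain cis to CH2SiMe3 (Z-allylsilane).

Step 8
Reactants: 12 (3Z,5S,7E,10S)-1-[(tert-butyldimethylsilyl)oxy]-10-chloro-8,12-dimethyl-4-[(trimethylsilyl)methyl]trideca-3,7,12-trien-5-ol
Product: 13 (3Z,5S,7E,10S)-1-[(tert-butyldimethylsilyl)oxy]-10-chloro-8,12-dimethyl-4-[(trimethylsilyl)methyl]trideca-3,7,12-trien-5-yl acetate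
Conditions: Ac2O, pyridine, DMAP (cat.), CH2Cl2, 0 °C to rt
Reagents that add atoms: acetic anhydride, CC(=O)OC(C)=O
Why: standard acylation installs the C7 acetate of the target before any other hydroxyl exists, so no later differentiation of alcohols is needed.

Step 9
Reactants: 13 (3Z,5S,7E,10S)-1-[(tert-butyldimethylsilyl)oxy]-10-chloro-8,12-dimethyl-4-[(trimethylsilyl)methyl]trideca-3,7,12-trien-5-yl acetate
Product: 14 (1R,3S,4aS,7S,8aS)-1-{2-[(tert-butyldimethylsilyl)oxy]ethyl}-7-chloro-5,5,8a-trimethyl-2-methylidenedecahydronaphthalen-3-yl acetate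
Conditions: (R,R)-N,N'-bis(3,5-di-tert-butylsalicylidene)-1,2-cyclohexanediaminocobalt, Co(C36H52N2O2), divalent cobalt (10 mol %); N-fluoro-2,4,6-trimethylpyridinium tetrafluoroborate (1.1 equiv); PhSiH3 (1.1 equiv, slow addition); CH2Cl2, 0 °C
Reagents that add atoms: none
Why: Proposed new method: a cobalt hydride formed from the divalent cobalt salen complex, the N-fluoropyridinium salt and PhSiH3 should transfer a hydrogen atom only to the unhindered 1,1-disubstituted C18=C4 alkene; the tertiary C4 radical (or the cation released when its alkylcobalt is oxidised) closes ring A by 6-endo attack on C5 of the C5=C10 alkene, the tertiary C10 centre then closes ring B by 6-endo attack on C9 of the allylsilane (the C9–C10 bond), and the β-silyl C8 radical or cation is oxidised and desilylated by fluoride to leave the C8=C17 methylidene. The closest known reaction types are the cobalt-salen HAT-initiated radical–polar crossover bicyclisation of polyenes that ends on an arene and the oxidative radical allylation that ends by loss of silicon from an allylsilane; their union is new but is argued from the fact that the allylsilane intercepts either a radical or a cation at C10 productively, with the β-silicon easing the final oxidation. Both rings form through one chair–chair array, so the E-C5=C10 geometry gives the trans ring fusion (C5–H anti to the C10 methyl) and the Z-allylsilane geometry (C11 trans to C7) places the C9 side chain equatorial. The sense of folding is set by the C2 chloride, which must lie equatorial to avoid syn-axial contact with the C10 methyl and the axial C4 methyl, and the C7 acetate is matched because it is equatorial in the same fold. The step needs initiation at C18 in the presence of two trisubstituted alkenes and no protodesilylation, which the steric bias of hydrogen-atom transfer and the acid-free, collidine-buffered medium should secure, and it needs the hindered, acetate-flanked product alkene to survive, which the limiting charge of oxidant should secure.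

Step 10
Reactants: 14 (1R,3S,4aS,7S,8aS)-1-{2-[(tert-butyldimethylsilyl)oxy]ethyl}-7-chloro-5,5,8a-trimethyl-2-methylidenedecahydronaphthalen-3-yl acetate
Product: 15 (1R,3S,4aS,7S,8aS)-7-chloro-1-(2-hydroxyethyl)-5,5,8a-trimethyl-2-methylidenedecahydronaphthalen-3-yl acetate
Conditions: HF·pyridine, pyridine, THF, 0 °C to rt
Reagents that add atoms: none
Why: buffered fluoride desilylation should free the primary alcohol without touching the secondary acetate, the chloride or the methylidene.

Step 11
Reactants: 15 (1R,3S,4aS,7S,8aS)-7-chloro-1-(2-hydroxyethyl)-5,5,8a-trimethyl-2-methylidenedecahydronaphthalen-3-yl acetate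
Product: 16 (1R,3S,4aS,7S,8aS)-7-chloro-5,5,8a-trimethyl-2-methylidene-1-(2-oxoethyl)decahydronaphthalen-3-yl acetate
Conditions: Dess–Martin periodinane, NaHCO3, CH2Cl2, 0 °C
Reagents that add atoms: none
Why: Dess–Martin oxidation should give the C12 aldehyde under neutral conditions that avoid an acid-promoted carbonyl-ene reaction with the neighbouring methylidene.

Step 12
Reactants: 17 3-cyanopropanoic acid; 18 (4R)-4-benzyl-1,3-oxazolidin-2-one
Product: 20 4-[(4R)-4-benzyl-2-oxo-1,3-oxazolidin-3-yl]-4-oxobutanenitrile, via mixed anhydride 19 (not isolated)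
Conditions: PivCl, Et3N, THF, −20 °C; then 18, LiCl, rt
Reagents that add atoms: none
Why: N-acylation of the oxazolidinone through the pivalic mixed anhydride (lithium chloride–amine protocol) should proceed without racemising the auxiliary.

Step 13
Reactants: 16 (1R,3S,4aS,7S,8aS)-7-chloro-5,5,8a-trimethyl-2-methylidene-1-(2-oxoethyl)decahydronaphthalen-3-yl acetate; 20 4-[(4R)-4-benzyl-2-oxo-1,3-oxazolidin-3-yl]-4-oxobutanenitrile
Product: 22 (1R,3S,4aS,7S,8aS)-1-{(2S,3R)-3-[(4R)-4-benzyl-2-oxo-1,3-oxazolidine-3-carbonyl]-4-cyano-2-hydroxybutyl}-7-chloro-5,5,8a-trimethyl-2-methylidenedecahydronaphthalen-3-yl acetate, via boron enolate 21 (not isolated)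
Conditions: 20, Bu2BOTf, iPr2NEt, CH2Cl2, −78 to 0 °C; then 16, −78 to 0 °C; pH 7 buffer, MeOH, H2O2, 0 °C
Reagents that add atoms: none
Why: Evans syn-aldol, in which the Z-boron enolate of the (R)-benzyl imide should react through a Zimmerman–Traxler chair on the face away from the benzyl group and so set 12S and 13R (syn) under reagent control, irrespective of the remote C9 centre.

Step 14
Reactants: 22 (1R,3S,4aS,7S,8aS)-1-{(2S,3R)-3-[(4R)-4-benzyl-2-oxo-1,3-oxazolidine-3-carbonyl]-4-cyano-2-hydroxybutyl}-7-chloro-5,5,8a-trimethyl-2-methylidenedecahydronaphthalen-3-yl acetate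
Product: 24 haterumaimide N, via primary amide 23 (not isolated)
Conditions: [PtH(PMe2OH)(PMe2O)2H] (5 mol %), EtOH/H2O 4:1, 80 °C; then iPr2NEt (2 equiv), 50 °C
Reagents that add atoms: water, O
Why: platinum-catalysed neutral nitrile hydration should give the primary amide, whose nitrogen then acylates on the activated N-acyloxazolidinone carbonyl (5-exo acyl transfer, auxiliary cleavage by a nitrogen nucleophile) to close the succinimide and release the auxiliary, with no stereocentre touched and the C7 acetate exposed to neither hydroxide nor alkoxide.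

**Compound list**

1 | (R)-epichlorohydrin | ClC[C@H]1CO1 | starting material
2 | (2R)-1-chloro-4-methylpent-4-en-2-ol | C=C(C)C[C@@H](O)CCl | intermediate
3 | (2R)-2-(2-methylprop-2-en-1-yl)oxirane | C=C(C)C[C@@H]1CO1 | intermediate
4 | (4R)-6-methylhept-6-en-1-yn-4-ol | C=C(C)C[C@@H](O)CC#C | intermediate
5 | (4S)-4-chloro-6-methylhept-6-en-1-yne | C=C(C)C[C@H](Cl)CC#C | intermediate
6 | [(1E,4S)-4-chloro-2,6-dimethylhepta-1,6-dien-1-yl]dimethylalane | C=C(C)C[C@H](Cl)C/C(C)=C/[Al](C)C | intermediate
7 | (3E,6S)-6-chloro-4,8-dimethylnona-3,8-dien-1-ol | C=C(C)C[C@H](Cl)C/C(C)=C/CCO | intermediate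
8 | (3E,6S)-6-chloro-4,8-dimethylnona-3,8-dienal | C=C(C)C[C@H](Cl)C/C(C)=C/CC=O | intermediate
9 | tert-butyl(but-3-yn-1-yloxy)dimethylsilane | C#CCCO[Si](C)(C)C(C)(C)C | starting material
10 | ethyl{4-[(tert-butyldimethylsilyl)oxy]but-1-yn-1-yl}zinc | CC[Zn]C#CCCO[Si](C)(C)C(C)(C)C | intermediate
11 | (5S,7E,10S)-1-[(tert-butyldimethylsilyl)oxy]-10-chloro-8,12-dimethyltrideca-7,12-dien-3-yn-5-ol | C=C(C)C[C@H](Cl)C/C(C)=C/C[C@H](O)C#CCCO[Si](C)(C)C(C)(C)C | intermediate
12 | (3Z,5S,7E,10S)-1-[(tert-butyldimethylsilyl)oxy]-10-chloro-8,12-dimethyl-4-[(trimethylsilyl)methyl]trideca-3,7,12-trien-5-ol | C=C(C)C[C@H](Cl)C/C(C)=C/C[C@H](O)/C(C[Si](C)(C)C)=C/CCO[Si](C)(C)C(C)(C)C | intermediate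
13 | (3Z,5S,7E,10S)-1-[(tert-butyldimethylsilyl)oxy]-10-chloro-8,12-dimethyl-4-[(trimethylsilyl)methyl]trideca-3,7,12-trien-5-yl acetate | C=C(C)C[C@H](Cl)C/C(C)=C/C[C@H](OC(C)=O)/C(C[Si](C)(C)C)=C/CCO[Si](C)(C)C(C)(C)C | intermediate
14 | (1R,3S,4aS,7S,8aS)-1-{2-[(tert-butyldimethylsilyl)oxy]ethyl}-7-chloro-5,5,8a-trimethyl-2-methylidenedecahydronaphthalen-3-yl acetate | C=C1[C@@H](OC(C)=O)C[C@H]2C(C)(C)C[C@H](Cl)C[C@]2(C)[C@H]1CCO[Si](C)(C)C(C)(C)C | intermediate
15 | (1R,3S,4aS,7S,8aS)-7-chloro-1-(2-hydroxyethyl)-5,5,8a-trimethyl-2-methylidenedecahydronaphthalen-3-yl acetate | C=C1[C@@H](OC(C)=O)C[C@H]2C(C)(C)C[C@H](Cl)C[C@]2(C)[C@H]1CCO | intermediate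
16 | (1R,3S,4aS,7S,8aS)-7-chloro-5,5,8a-trimethyl-2-methylidene-1-(2-oxoethyl)decahydronaphthalen-3-yl acetate | C=C1[C@@H](OC(C)=O)C[C@H]2C(C)(C)C[C@H](Cl)C[C@]2(C)[C@H]1CC=O | intermediate
17 | 3-cyanopropanoic acid | N#CCCC(=O)O | starting material
18 | (4R)-4-benzyl-1,3-oxazolidin-2-one | O=C1N[C@H](Cc2ccccc2)CO1 | starting material
19 | 3-cyanopropanoic pivalic anhydride | N#CCCC(=O)OC(=O)C(C)(C)C | intermediate
20 | 4-[(4R)-4-benzyl-2-oxo-1,3-oxazolidin-3-yl]-4-oxobutanenitrile | N#CCCC(=O)N1C(=O)OC[C@H]1Cc1ccccc1 | intermediate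
21 | (Z)-dibutylboron enolate of 20 | N#CC/C=C(\OB(CCCC)CCCC)N1C(=O)OC[C@H]1Cc1ccccc1 | intermediate
22 | (1R,3S,4aS,7S,8aS)-1-{(2S,3R)-3-[(4R)-4-benzyl-2-oxo-1,3-oxazolidine-3-carbonyl]-4-cyano-2-hydroxybutyl}-7-chloro-5,5,8a-trimethyl-2-methylidenedecahydronaphthalen-3-yl acetate | C=C1[C@@H](OC(C)=O)C[C@H]2C(C)(C)C[C@H](Cl)C[C@]2(C)[C@H]1C[C@H](O)[C@@H](CC#N)C(=O)N1C(=O)OC[C@H]1Cc1ccccc1 | intermediate
23 | primary amide from hydration of the nitrile of 22 (12S,13R; auxiliary still attached) | C=C1[C@@H](OC(C)=O)C[C@H]2C(C)(C)C[C@H](Cl)C[C@]2(C)[C@H]1C[C@H](O)[C@@H](CC(N)=O)C(=O)N1C(=O)OC[C@H]1Cc1ccccc1 | intermediate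
24 | haterumaimide N | C=C1[C@@H](OC(C)=O)C[C@H]2C(C)(C)C[C@H](Cl)C[C@]2(C)[C@H]1C[C@H](O)[C@H]1CC(=O)NC1=O | target

**Count and risks**

Total: 14 steps. Longest linear sequence: 13 steps (steps 1–11, 13 and 14; step 12 prepares the aldol partner).

Steps most likely to fail:

1. Step 9 (proposed new method). The C4 radical may be reduced before it cyclises, the cascade may stop after ring A, the silyl group may be lost before ring B closes, or the product methylidene may react further with the cobalt hydride. Fallback with known chemistry, setting out from 13 and returning at 14: cobalt-catalysed Markovnikov hydrochlorination of the terminal 1,1-disubstituted alkene (Co(BF4)2·6H2O with a salicylaldimine ligand, TsCl, PhSiH3, EtOH) gives the tertiary chloride F1. Ionisation of F1 with SnCl4 (2,6-di-tert-butyl-4-methylpyridine, CH2Cl2, −78 °C) then starts a classical Lewis-acid cation–olefin bicyclisation terminated by the allylsilane with loss of Me3SiCl, through the same chair–chair fold, to reach 14.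

2. Step 14. Ring closure of the amide may stall, the C12 hydroxyl may add to the activated nitrile or acyl group (lactonisation), or retro-aldol cleavage may occur on heating with base. Fallback, setting out from 22 and returning at 24: silylation of the C12 hydroxyl (TESOTf, 2,6-lutidine, CH2Cl2, −78 °C) gives the triethylsilyl ether F2. The same platinum-catalysed hydration gives the protected primary amide F3. Anionic closure with DBU in MeCN at rt, now free of retro-aldol and lactone pathways, gives the O-triethylsilyl imide F4 with release of the auxiliary. HF·pyridine then frees the C12 hydroxyl to give 24.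

3. Step 6. Facial selectivity of the alkynyl transfer may be poor for this unbranched aldehyde, and the C5=C10 alkene may migrate into conjugation or the aldehyde may self-condense on the titanium/zinc alkoxides. Fallback, setting out from 8 and returning at 11: addition of the lithium acetylide of 9 (n-BuLi, THF, −78 °C) gives the C7-epimeric propargylic alcohols F5. Dess–Martin oxidation gives the ynone F6. Noyori asymmetric transfer hydrogenation with RuCl[(S,S)-TsDPEN](p-cymene) in iPrOH, where the alkynyl group plays the π-substituent role, then sets the (S)-carbinol and gives 11.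

Further compounds
F1 | step 9 | tertiary chloride from Markovnikov HCl addition to the terminal alkene of 13 (other centres and alkene geometries as in 13) | CC(C)(Cl)C[C@H](Cl)C/C(C)=C/C[C@H](OC(C)=O)/C(C[Si](C)(C)C)=C/CCO[Si](C)(C)C(C)(C)C
F2 | step 14 | C12 O-triethylsilyl ether of 22 | C=C1[C@@H](OC(C)=O)C[C@H]2C(C)(C)C[C@H](Cl)C[C@]2(C)[C@H]1C[C@H](O[Si](CC)(CC)CC)[C@@H](CC#N)C(=O)N1C(=O)OC[C@H]1Cc1ccccc1
F3 | step 14 | C12 O-triethylsilyl primary amide (auxiliary still attached) | C=C1[C@@H](OC(C)=O)C[C@H]2C(C)(C)C[C@H](Cl)C[C@]2(C)[C@H]1C[C@H](O[Si](CC)(CC)CC)[C@@H](CC(N)=O)C(=O)N1C(=O)OC[C@H]1Cc1ccccc1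
F4 | step 14 | 12-O-triethylsilyl haterumaimide N | C=C1[C@@H](OC(C)=O)C[C@H]2C(C)(C)C[C@H](Cl)C[C@]2(C)[C@H]1C[C@H](O[Si](CC)(CC)CC)[C@H]1CC(=O)NC1=O
F5 | step 6 | (7E,10S)-1-[(tert-butyldimethylsilyl)oxy]-10-chloro-8,12-dimethyltrideca-7,12-dien-3-yn-5-ol, mixture of C5 epimers | C=C(C)C[C@H](Cl)C/C(C)=C/CC(O)C#CCCO[Si](C)(C)C(C)(C)C
F6 | step 6 | (7E,10S)-1-[(tert-butyldimethylsilyl)oxy]-10-chloro-8,12-dimethyltrideca-7,12-dien-3-yn-5-one | C=C(C)C[C@H](Cl)C/C(C)=C/CC(=O)C#CCCO[Si](C)(C)C(C)(C)C
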